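**Analysis of the target**

Vidalol B is an achiral triaryl polyphenol in which three benzene rings are joined by two CH2 bridges. The central phloroglucinol ring (ring B) carries bromine at B1, hydroxyls at B2, B4 and B6, and identical benzyl arms at B3 and B5. Each arm ends in a ring A in which A1 bears the CH2, A2 and A3 bear bromine, A4 and A5 bear hydroxyl, and A6 bears hydrogen. There is no stereocentre or stereogenic axis, and a mirror plane through B1 and B4 makes the two arms equivalent, so every operation on ring A can be run on both arms at once. The sensitive groups are the two catechols (readily oxidised to ortho-quinones, especially as anions in air), the phloroglucinol ring (easily protonated at carbon, which invites loss of the B1 bromine or of a benzyl arm in acid) and the doubly activated diarylmethane CH2 groups. The difficulty lies in the substitution pattern: four contiguous substituted carbons A2–A5 on each outer ring, five aryl bromides in defined positions, and exactly two of three equivalent ring B carbons alkylated. The strategy rests on the sequence A3(Br)–A4(OH)–A5(OH) with A1 para to A4: A4 is a phenol whose one ortho carbon already bears bromine and whose para carbon bears the benzylic CH2, so its only free ortho carbon is A5. A formyl group can be delivered there by chelation and then exchanged for oxygen, and once A5 is oxygenated, A2 is the carbon para to it, which is where the last outer-ring bromine belongs.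

**Retrosynthetic reasoning**

10 to 9. The three O–CH3 bonds of ring B are cut first. Ring B is carried as its trimethyl ether because it must act as a clean C-nucleophile early on and then survive alkaline peroxide and bromination; a free phloroglucinol would be over-brominated and alkylated without control. The forward step has to cleave three aryl methyl ethers with a boron Lewis acid without touching five C–Br bonds or the CH2 bridges.

9 to 8. The C–Br bonds at B1 and at both A2 carbons are cut next. These are the most nucleophilic carbons left in 8: B1 is the only free position of a trialkoxy ring, and A2 is para to the A5 hydroxyl. The A3 bromines are not cut here because they are bought with 1 and are what forces the oxygen to A5. The forward step must place three bromine atoms regioselectively with an electrophilic brominating agent without oxidising the catechols.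

8 to 6 (through 7). Both A5–O bonds are cut, each oxygen being traced back to a formyl group. Direct hydroxylation of a bromophenol at A5 has no dependable regiochemistry or stopping point, whereas a formyl group ortho to a phenol is a masked hydroxyl that can be placed with certainty. The forward reaction must make the aryl group, not the formyl hydrogen, migrate to oxygen at both arms and must not destroy the catechol it creates.

6 to 4 and 5. The two A5–C(formyl) bonds are cut. In 4 each phenol has only one open ortho carbon, so a phenoxide-directed formylation with 5 has no regiochemical choice. Ring B has no phenoxide and is not a substrate. Each arm needs two molecules of 5, one that becomes the formyl group and one that accepts hydride, so four molecules of 5 are consumed per molecule of 4.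

4 to 3 and two molecules of 2. The B3–CH2 and B5–CH2 bonds are cut, not the CH2–A1 bonds. Ring B as 3 is by far the strongest π-nucleophile available, and 2 is a para-hydroxybenzyl alcohol that ionises under mild acid. The three CH positions of 3 are equivalent, so double alkylation can give only one constitution; the forward reaction only has to stop at two arms.

2 to 1. The benzylic C–O bond is traced back to the aldehyde 1 by hydride reduction. Compound 1 already holds the A3 bromine, the A4 hydroxyl and the A1 carbon in the right relationship.

**Alternatives that were turned down**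

Alternative 1: Both arms would be attached at the CH2–A1 bonds. Ring B would supply the two benzylic carbons as the formyl groups of 2,4,6-trimethoxybenzene-1,3-dicarbaldehyde A2, and ring A would arrive as (2,3-dibromo-4,5-dimethoxyphenyl)magnesium bromide A3.
- Forward key step: two equivalents of A3 add to A2 to give the bis-carbinol A1 (a diastereomer mixture of no consequence), followed by ionic deoxygenation of both carbinols, B1 bromination and ether cleavage.
- For it: every outer-ring bromine and oxygen is fixed before the coupling, so no catechol meets bromine and there is no late A2-versus-A6 question. The dialdehyde also guarantees exactly two arms. On both points it is stronger than the chosen route.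
- Against it: A3 has bromine on the carbon next to the C–Mg bond and will eliminate to an aryne unless it is made by a selective halogen–magnesium exchange and kept cold. A2 is a doubly ortho-methoxylated, electron-rich and hindered aldehyde, and the second addition must occur next to a bulky magnesium alkoxide. Both building blocks need several steps, and a deoxygenation step is added.
- Comparison: the chosen route accepts a late bromination but attaches both arms in one acid-catalysed step from a commodity aldehyde, with no organometallic reagent and fewer steps overall.

Alternative 2: Ring B itself would be opened at one C–C bond, leading back to the open-chain methyl 4-(2,3-dibromo-4,5-dimethoxybenzyl)-7-(2,3-dibromo-4,5-dimethoxyphenyl)-3,5-dioxoheptanoate A5, which already carries both arms.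
- Forward key step: with excess strong base the C6 methylene is deprotonated and acylated by the ester carbon in a Claisen closure; loss of methanol and enolisation give 2,4-bis(2,3-dibromo-4,5-dimethoxybenzyl)benzene-1,3,5-triol A4.
- For it: it mirrors the likely biosynthesis and ring B appears as the free triol, so no ring B ether has to be cleaved. The number and position of the arms are written into the chain, which is stronger than a stoichiometry-controlled double benzylation.
- Against it: A5 is a labile poly-β-carbonyl compound that must be assembled by successive enolate alkylations with C-versus-O and C2/C4/C6 regiochemical problems. The closure requires deprotonation at the least acidic carbon and competes with lactonisation through the enol oxygen of the far ketone, the usual fate of 3,5-diketo esters. The free phloroglucinol A4 must then be monobrominated and four methyl ethers removed.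
- Comparison: the chosen route uses an aromatic ring B from the start and forms only reliable aryl–CH2 and aryl–O bonds, at the price of three methyl ethers to cleave at the end.

Alternative 3: The three ring B C–O bonds would be cut and 1,3,5-tribromobenzene A8 used as a masked ring B. Each arm would be introduced by deprotonation between two bromines, addition to 4-benzyloxy-3-methoxybenzaldehyde A9 and deoxygenation, giving 1,3,5-tribromo-2,4-bis(4-benzyloxy-3-methoxybenzyl)benzene A7.
- Forward key step: all three ring B bromines of A7 are exchanged for methoxy groups by NaOMe under CuI catalysis, which gives 2,4-bis(4-benzyloxy-3-methoxybenzyl)-1,3,5-trimethoxybenzene A6.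
- For it: the arms are introduced one at a time by metalation, so their number is controlled exactly, which is better than the chosen double Friedel–Crafts step. No acid-labile para-hydroxybenzyl cation is involved.
- Against it: three Ullmann-type substitutions are needed on a crowded ring, one at a bromine flanked by two benzyl groups, and each competes with hydrodebromination to give mixtures that are hard to separate. After A6 the outer rings are still unfinished: debenzylation, two brominations per outer ring plus B1 (five late C–Br bonds against three in the chosen plan) and cleavage of five methyl ethers.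
- Comparison: it is the longest of the four routes. The chosen route uses the innate nucleophilicity of 3 instead of building it by late C–O coupling.

Key step: step 4

Remark on the chemistry: in the steps that act on both arms, the half-converted species are passing stages of the same reaction and are not numbered; the one intermediate of a different functional type (7) is. Each of these steps uses its reaction partner once per arm, and the amounts on the Reactants lines are counted per molecule of the two-armed substrate.

Step 1
Reactants: 1 3-bromo-4-hydroxybenzaldehyde
Product: 2 2-bromo-4-(hydroxymethyl)phenol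
Conditions: NaBH4, MeOH, 0 °C to rt; aq. NH4Cl work-up
Reagents that add atoms: none
Why: Hydride reduction of an aryl aldehyde; the phenol and aryl bromide are inert, and the near-neutral work-up keeps the acid-labile para-hydroxybenzyl alcohol from ionising.

Step 2
Reactants: 3 1,3,5-trimethoxybenzene; 2 2-bromo-4-(hydroxymethyl)phenol (2.0 equiv, added slowly)
Product: 4 2,4-bis(3-bromo-4-hydroxybenzyl)-1,3,5-trimethoxybenzene
Conditions: TsOH·H2O (10 mol %), CH2Cl2/(CF3)2CHOH 4:1, 0 °C to rt
Reagents that add atoms: none
Why: Friedel–Crafts benzylation: the para hydroxyl lets 2 ionise under mild acid to a quinone-methide-type cation, which is trapped by ring B, the strongest π-nucleophile present. The three CH positions of 3 are equivalent, so two alkylations give a single constitution; a third should be slowed by the two flanking methoxy groups that turn their methyls toward B1, and is limited by stoichiometry and slow addition.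

Step 3
Reactants: 4 2,4-bis(3-bromo-4-hydroxybenzyl)-1,3,5-trimethoxybenzene; 5 formaldehyde (4.0 equiv consumed, charged as paraformaldehyde in excess)
Product: 6 2,4-bis(3-bromo-5-formyl-4-hydroxybenzyl)-1,3,5-trimethoxybenzene
Conditions: MgCl2 (anhydrous, 4 equiv), Et3N (8 equiv), (CH2O)n (excess), THF, reflux; then cold 1 M HCl (brief)
Reagents that add atoms: formaldehyde (a second molecule of 5 for the second arm), C=O
Why: Magnesium-mediated ortho-formylation of phenols: the aryloxymagnesium chloride delivers coordinated formaldehyde to the ortho carbon, and the resulting benzylic alkoxide is oxidised to the aldehyde by Oppenauer-type hydride transfer to a second formaldehyde, so each arm builds in one molecule of 5 as its formyl group and turns another into methanol. A3 is blocked by bromine and A1 by the CH2, so A5 is the only site; the reaction is established for 2-bromophenols, and ring B has no phenoxide and stays untouched.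

Step 4
Reactants: 6 2,4-bis(3-bromo-5-formyl-4-hydroxybenzyl)-1,3,5-trimethoxybenzene
Product: 8 2,4-bis(3-bromo-4,5-dihydroxybenzyl)-1,3,5-trimethoxybenzene, via bis-formate 7 (not isolated)
Conditions: 30% aq. H2O2 (2.4 equiv), NaOH (2.2 equiv), THF/H2O, 0 °C to rt, Ar; then Na2S2O3, 1 M HCl
Reagents that add atoms: hydrogen peroxide, OO
Why: This is a Dakin oxidation, a known reaction of ortho-hydroxybenzaldehydes including 3-bromosalicylaldehydes. Hydroperoxide anion adds to each formyl carbon of the bis-phenoxide of 6 to give a tetrahedral peroxy adduct; the aryl group then shifts from carbon to the neighbouring peroxide oxygen with loss of hydroxide, which forms the A5–O bond and gives the bis(aryl formate) 7, and hydroxide cleaves the formates in the same flask to 8 and formate. No ring is closed and no stereocentre is formed. The selectivity needed is aryl over hydride migration, since hydride migration would give a salicylic acid; the phenoxide at A4, ortho to the migrating carbon, raises the migratory aptitude of the ring and secures it, while the A3 bromine is meta to the migrating carbon and should cost little. The position of the new oxygen is not a selectivity question, because it replaces the formyl group at the same carbon. About one equivalent of NaOH per formyl group is used, so the liberated formic acid consumes the base and the catechol ends un-ionised near neutral pH, which together with exclusion of air should protect it from over-oxidation. The trimethoxyphenyl ring, the aryl bromides and the CH2 bridges are not expected to react with cold alkaline peroxide.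

Step 5
Reactants: 8 2,4-bis(3-bromo-4,5-dihydroxybenzyl)-1,3,5-trimethoxybenzene
Product: 9 1-bromo-3,5-bis(2,3-dibromo-4,5-dihydroxybenzyl)-2,4,6-trimethoxybenzene
Conditions: Br2 (3.0 equiv), AcOH/CH2Cl2, 0 °C, dark; then aq. Na2S2O3
Reagents that add atoms: bromine, BrBr
Why: Electrophilic aromatic bromination: B1 is the only free carbon of the trialkoxy ring and should react readily. On each catechol ring the A4 hydroxyl has no free ortho or para carbon, so the A5 hydroxyl directs, and attack para to it (A2) is preferred over ortho (A6), the same preference that turns 5-bromovanillin into 5,6-dibromovanillin. The acidic, non-aqueous medium disfavours oxidation to ortho-quinones.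

Step 6
Reactants: 9 1-bromo-3,5-bis(2,3-dibromo-4,5-dihydroxybenzyl)-2,4,6-trimethoxybenzene
Product: 10 vidalol B
Conditions: BBr3 (excess), CH2Cl2, −78 °C to rt; then ice/H2O
Reagents that add atoms: none
Why: Lewis-acid cleavage of aryl methyl ethers: BBr3 binds each ether oxygen, bromide removes the methyl group by SN2 attack, and the aryloxyboranes are hydrolysed on work-up. Aryl bromides and CH2 bridges are inert, and the free catechol hydroxyls only consume reagent as borates.

**Compound list**

1 | 3-bromo-4-hydroxybenzaldehyde | O=Cc1ccc(O)c(Br)c1 | starting material
2 | 2-bromo-4-(hydroxymethyl)phenol | OCc1ccc(O)c(Br)c1 | intermediate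
3 | 1,3,5-trimethoxybenzene | COc1cc(OC)cc(OC)c1 | starting material
4 | 2,4-bis(3-bromo-4-hydroxybenzyl)-1,3,5-trimethoxybenzene | COc1cc(OC)c(Cc2ccc(O)c(Br)c2)c(OC)c1Cc1ccc(O)c(Br)c1 | intermediate
5 | formaldehyde (used as paraformaldehyde) | C=O | starting material
6 | 2,4-bis(3-bromo-5-formyl-4-hydroxybenzyl)-1,3,5-trimethoxybenzene | COc1cc(OC)c(Cc2cc(Br)c(O)c(C=O)c2)c(OC)c1Cc1cc(Br)c(O)c(C=O)c1 | intermediate
7 | 2,4-bis(3-bromo-5-formyloxy-4-hydroxybenzyl)-1,3,5-trimethoxybenzene | COc1cc(OC)c(Cc2cc(Br)c(O)c(OC=O)c2)c(OC)c1Cc1cc(Br)c(O)c(OC=O)c1 | intermediate
8 | 2,4-bis(3-bromo-4,5-dihydroxybenzyl)-1,3,5-trimethoxybenzene | COc1cc(OC)c(Cc2cc(Br)c(O)c(O)c2)c(OC)c1Cc1cc(Br)c(O)c(O)c1 | intermediate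
9 | 1-bromo-3,5-bis(2,3-dibromo-4,5-dihydroxybenzyl)-2,4,6-trimethoxybenzene | COc1c(Br)c(OC)c(Cc2cc(O)c(O)c(Br)c2Br)c(OC)c1Cc1cc(O)c(O)c(Br)c1Br | intermediate
10 | vidalol B | Oc1cc(Cc2c(O)c(Br)c(O)c(Cc3cc(O)c(O)c(Br)c3Br)c2O)c(Br)c(Br)c1O | target

Total step count: 6. Longest linear sequence: 6 steps (1 to 2 to 4 to 6 to 8 to 9 to 10).

**Steps least certain to work**

Step 4 (key step). The most likely failure is over-oxidation of the newly formed catechols in the alkaline peroxide medium, because catecholate anions are very easily oxidised. Stalling after the first arm and some hydride migration are also possible, since the A3 bromine makes the ring less electron-rich and the phenol more acidic. Fallback: the alkaline medium is left altogether. Setting out from 6, both phenols are methylated (MeI, K2CO3, DMF) to 2,4-bis(3-bromo-5-formyl-4-methoxybenzyl)-1,3,5-trimethoxybenzene F1. Baeyer–Villiger oxidation of the two ortho-methoxybenzaldehydes (mCPBA, NaHCO3, CH2Cl2) should give the bis(aryl formate) 2,4-bis(3-bromo-5-formyloxy-4-methoxybenzyl)-1,3,5-trimethoxybenzene F2, and methanolysis (K2CO3, MeOH) the bis-phenol 2,4-bis(3-bromo-5-hydroxy-4-methoxybenzyl)-1,3,5-trimethoxybenzene F3, in a sequence where no catechol anion ever exists. Br2 (3 equiv, AcOH) should brominate B1 and both A2 carbons, para to the free A5 hydroxyl, to 1-bromo-3,5-bis(2,3-dibromo-5-hydroxy-4-methoxybenzyl)-2,4,6-trimethoxybenzene F4. BBr3 then cleaves all five methyl ethers, and the sequence comes back to the route at 10.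

Step 5. Bromine may oxidise the free catechols to ortho-quinones, may attack A6 instead of or in addition to A2, or may attack an ipso carbon (A1 or a benzylated ring B carbon) with loss of a benzyl arm, since both fragments would be stabilised cations. Fallback: setting out from 8, the four catechol hydroxyls are methylated (MeI, K2CO3, acetone, Ar) to 2,4-bis(3-bromo-4,5-dimethoxybenzyl)-1,3,5-trimethoxybenzene F5. Br2 (3 equiv, AcOH, NaOAc) should then give 1-bromo-3,5-bis(2,3-dibromo-4,5-dimethoxybenzyl)-2,4,6-trimethoxybenzene F6; here A2 is para to an in-plane methoxy group, A6 is screened by its methyl, and no oxidisable catechol is present. Excess BBr3 cleaves all seven ethers, and the route is rejoined at 10.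

Step 2. The alkylation may spread over one, two and three arms instead of stopping at two, and 2 may condense with itself through the free ortho carbon of its own phenol ring. Fallback: setting out from 3, monobromination (NBS, MeCN, 0 °C) gives 2-bromo-1,3,5-trimethoxybenzene F7, in which the future B1 bromine blocks the third position so that an excess of 2 can be used. F7 and 2 under the conditions of step 2 should give 1-bromo-3,5-bis(3-bromo-4-hydroxybenzyl)-2,4,6-trimethoxybenzene F8. The formylation of step 3 leads to 1-bromo-3,5-bis(3-bromo-5-formyl-4-hydroxybenzyl)-2,4,6-trimethoxybenzene F9. The Dakin oxidation of step 4 then passes through the bis(aryl formate) 1-bromo-3,5-bis(3-bromo-5-formyloxy-4-hydroxybenzyl)-2,4,6-trimethoxybenzene F10 to 1-bromo-3,5-bis(3-bromo-4,5-dihydroxybenzyl)-2,4,6-trimethoxybenzene F11. Two equivalents of Br2 then suffice, and the route is rejoined at 9. This is held in reserve because the B1 bromine on an electron-rich ring is exposed to acid during benzylation (possible bromine transfer) and both alkylations then occur at more crowded positions.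

Step 6. As ring B is unmasked in the presence of HBr, ipso-protonation of the phloroglucinol may cause loss of the B1 bromine or cleavage of a benzyl–ring B bond. Fallback: the order of the last two steps is reversed. Setting out from 8, BBr3 is applied first to give 2,4-bis(3-bromo-4,5-dihydroxybenzyl)benzene-1,3,5-triol F12. The three brominations (Br2, 3 equiv, AcOH, low temperature, short contact) become the final step and come back to the route at 10, so the acid-labile B1–Br bond never meets BBr3.

**Further compounds**

F1 | step 4 | 2,4-bis(3-bromo-5-formyl-4-methoxybenzyl)-1,3,5-trimethoxybenzene | COc1cc(OC)c(Cc2cc(Br)c(OC)c(C=O)c2)c(OC)c1Cc1cc(Br)c(OC)c(C=O)c1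
F2 | step 4 | 2,4-bis(3-bromo-5-formyloxy-4-methoxybenzyl)-1,3,5-trimethoxybenzene | COc1cc(OC)c(Cc2cc(Br)c(OC)c(OC=O)c2)c(OC)c1Cc1cc(Br)c(OC)c(OC=O)c1
F3 | step 4 | 2,4-bis(3-bromo-5-hydroxy-4-methoxybenzyl)-1,3,5-trimethoxybenzene | COc1cc(OC)c(Cc2cc(Br)c(OC)c(O)c2)c(OC)c1Cc1cc(Br)c(OC)c(O)c1
F4 | step 4 | 1-bromo-3,5-bis(2,3-dibromo-5-hydroxy-4-methoxybenzyl)-2,4,6-trimethoxybenzene | COc1c(Br)c(OC)c(Cc2cc(O)c(OC)c(Br)c2Br)c(OC)c1Cc1cc(O)c(OC)c(Br)c1Br
F5 | step 5 | 2,4-bis(3-bromo-4,5-dimethoxybenzyl)-1,3,5-trimethoxybenzene | COc1cc(OC)c(Cc2cc(Br)c(OC)c(OC)c2)c(OC)c1Cc1cc(Br)c(OC)c(OC)c1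
F6 | step 5 | 1-bromo-3,5-bis(2,3-dibromo-4,5-dimethoxybenzyl)-2,4,6-trimethoxybenzene | COc1c(Br)c(OC)c(Cc2cc(OC)c(OC)c(Br)c2Br)c(OC)c1Cc1cc(OC)c(OC)c(Br)c1Br
F7 | step 2 | 2-bromo-1,3,5-trimethoxybenzene | COc1cc(OC)c(Br)c(OC)c1
F8 | step 2 | 1-bromo-3,5-bis(3-bromo-4-hydroxybenzyl)-2,4,6-trimethoxybenzene | COc1c(Br)c(OC)c(Cc2ccc(O)c(Br)c2)c(OC)c1Cc1ccc(O)c(Br)c1
F9 | step 2 | 1-bromo-3,5-bis(3-bromo-5-formyl-4-hydroxybenzyl)-2,4,6-trimethoxybenzene | COc1c(Br)c(OC)c(Cc2cc(Br)c(O)c(C=O)c2)c(OC)c1Cc1cc(Br)c(O)c(C=O)c1
F10 | step 2 | 1-bromo-3,5-bis(3-bromo-5-formyloxy-4-hydroxybenzyl)-2,4,6-trimethoxybenzene | COc1c(Br)c(OC)c(Cc2cc(Br)c(O)c(OC=O)c2)c(OC)c1Cc1cc(Br)c(O)c(OC=O)c1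
F11 | step 2 | 1-bromo-3,5-bis(3-bromo-4,5-dihydroxybenzyl)-2,4,6-trimethoxybenzene | COc1c(Br)c(OC)c(Cc2cc(Br)c(O)c(O)c2)c(OC)c1Cc1cc(Br)c(O)c(O)c1
F12 | step 6 | 2,4-bis(3-bromo-4,5-dihydroxybenzyl)benzene-1,3,5-triol | Oc1cc(O)c(Cc2cc(Br)c(O)c(O)c2)c(O)c1Cc1cc(Br)c(O)c(O)c1
A1 | alternative 1 | bis-carbinol [2,4,6-trimethoxy-1,3-phenylene]bis[(2,3-dibromo-4,5-dimethoxyphenyl)methanol], diastereomer mixture | COc1cc(OC)c(C(O)c2cc(OC)c(OC)c(Br)c2Br)c(OC)c1C(O)c1cc(OC)c(OC)c(Br)c1Br
A2 | alternative 1 | 2,4,6-trimethoxybenzene-1,3-dicarbaldehyde | COc1cc(OC)c(C=O)c(OC)c1C=O
A3 | alternative 1 | (2,3-dibromo-4,5-dimethoxyphenyl)magnesium bromide | COc1cc([Mg]Br)c(Br)c(Br)c1OC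
A4 | alternative 2 | 2,4-bis(2,3-dibromo-4,5-dimethoxybenzyl)benzene-1,3,5-triol | Oc1cc(O)c(Cc2cc(OC)c(OC)c(Br)c2Br)c(O)c1Cc1cc(OC)c(OC)c(Br)c1Br
A5 | alternative 2 | methyl 4-(2,3-dibromo-4,5-dimethoxybenzyl)-7-(2,3-dibromo-4,5-dimethoxyphenyl)-3,5-dioxoheptanoate (racemic) | COC(=O)CC(=O)C(Cc1cc(OC)c(OC)c(Br)c1Br)C(=O)CCc1cc(OC)c(OC)c(Br)c1Br
A6 | alternative 3 | 2,4-bis(4-benzyloxy-3-methoxybenzyl)-1,3,5-trimethoxybenzene | COc1cc(OC)c(Cc2ccc(OCc3ccccc3)c(OC)c2)c(OC)c1Cc1ccc(OCc2ccccc2)c(OC)c1
A7 | alternative 3 | 1,3,5-tribromo-2,4-bis(4-benzyloxy-3-methoxybenzyl)benzene | Brc1cc(Br)c(Cc2ccc(OCc3ccccc3)c(OC)c2)c(Br)c1Cc1ccc(OCc2ccccc2)c(OC)c1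
A8 | alternative 3 | 1,3,5-tribromobenzene | Brc1cc(Br)cc(Br)c1
A9 | alternative 3 | 4-benzyloxy-3-methoxybenzaldehyde | COc1cc(C=O)ccc1OCc1ccccc1
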